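**Overview**

- The plan rests on ring A (C1–C5, C10; eremophilane numbering, ring B = C5–C10). The unit C4(H)(CH3)–C5(CH3)–C6 with cis methyls is the carbon skeleton of (E)-2-methylbut-2-enal: C4=C5 is its alkene and C6 its formyl carbon.
- Ring A is made first by an enantioselective Diels–Alder union of tiglaldehyde with the (E)-dienyl ketal C3=C2–C1=C10–C9–C8(ketal)–C7, forming C3–C4 and C5–C10.
- Ring B follows by aldol condensation (C6–C7). C3–O comes from allylic oxidation of C1=C2 and an equilibrating metal–ammonia reduction on the bicyclic ketal.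
- The C9 enol and C9=C10 come from α'-hydroxylation and oxidation, which erases C10. C7=C11 comes from acetone by reductive aldol and dehydration.
- The C3 ester is built on the core: acylation with a phosphonopropanoic acid, then (Z)-selective olefination with 2-oxoethyl angelate.

Key step: step 3

Assumption: face selection in step 3 is assigned from the formyl C–H···O binding model for 2-substituted enals, which puts the diene on the Si face of C5 with the catalyst made from (R)-α,α-diphenylprolinol; the antipodal catalyst would serve in the same way if the sense proved opposite.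

**Route**

Step 1
Reactants: 1 ethyl 2-(2-methyl-1,3-dioxolan-2-yl)acetate (fructone, the commercial ethylene ketal of ethyl acetoacetate)
Product: 2 2-(2-methyl-1,3-dioxolan-2-yl)acetaldehyde
Conditions: i-Bu2AlH (1.05 equiv), CH2Cl2, −78 °C; aq. potassium sodium tartrate
Reagents that add atoms: none
Why: Partial ester reduction with i-Bu2AlH stops at the aluminium hemiacetal at −78 °C and releases the aldehyde on work-up, while the ketal is inert to hydride.

Step 2
Reactants: 2 2-(2-methyl-1,3-dioxolan-2-yl)acetaldehyde; 3 diethyl allylphosphonate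
Product: 4 2-methyl-2-[(2E)-penta-2,4-dien-1-yl]-1,3-dioxolane
Conditions: 3, n-BuLi, THF, −78 °C; then 2; then HMPA, −78 °C → rt
Reagents that add atoms: none
Why: Horner–Wadsworth–Emmons-type olefination in which the α-lithiated allylphosphonate adds through its α-carbon and the β-oxido phosphonate loses lithium diethyl phosphate on warming, which is expected to give the terminal (E)-diene; any (Z)-diene cannot easily reach the s-cis form and should stay behind in step 3.

Step 3
Reactants: 4 2-methyl-2-[(2E)-penta-2,4-dien-1-yl]-1,3-dioxolane; 5 tiglaldehyde, (2E)-2-methylbut-2-enal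
Product: 6 (1R,2S,6S)-1,6-dimethyl-2-[(2-methyl-1,3-dioxolan-2-yl)methyl]cyclohex-3-ene-1-carbaldehyde
Conditions: (R)-1-(2-methylphenyl)-3,3-diphenyltetrahydro-1H,3H-pyrrolo[1,2-c][1,3,2]oxazaborole (20 mol%), HNTf2 (18 mol%), 5 (3 equiv), CH2Cl2, −78 → −40 °C
Reagents that add atoms: none
Why: The N-protonated oxazaborolidine is a chiral boron Lewis acid that binds the formyl oxygen of the s-trans enal with the formyl C–H held against the ring oxygen, one phenyl group covers the Re face of C5, and the diene adds to the Si face in a concerted, asynchronous, suprafacial [4+2] cycloaddition. The closest known reaction type is the oxazaborolidinium-catalysed Diels–Alder reaction of 2-substituted enals with 1-substituted butadienes. Ring A (C1–C5, C10) closes as the cycloadduct ring itself, C3–C4 and C5–C10 forming in the one intermolecular [4+2] event. The cis C4/C5 methyls follow from the (E)-geometry of 5, and the absolute configuration at C4 and C5 from the shielded face of the bound aldehyde. C10 is set by the formyl-endo approach (side chain cis to CHO), but either C10 epimer is serviceable because C10 becomes sp2 in step 9. The step needs "ortho" regiochemistry, secured by pairing the larger HOMO coefficient at the unsubstituted diene terminus C3 with the β-carbon C4 of the activated enal, and a slight deficit of HNTf2 keeps free acid away from the ketal.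

Step 4
Reactants: 6 (1R,2S,6S)-1,6-dimethyl-2-[(2-methyl-1,3-dioxolan-2-yl)methyl]cyclohex-3-ene-1-carbaldehyde
Product: 8 (4aS,5S,8aS)-4a,5-dimethyl-4a,5,6,8a-tetrahydronaphthalen-2(1H)-one, via keto aldehyde 7 (not isolated)
Conditions: 1 M HCl, THF, rt; then KOH, MeOH, 0 °C → rt
Reagents that add atoms: water, O
Why: Ketal hydrolysis frees the methyl ketone, and in the intramolecular aldol condensation only the methyl (C7) enolate can reach the non-enolisable C6 aldehyde through a six-membered ring (6-enolexo closure of ring B), dehydration giving the C6=C7 enone without touching C4, C5 or C10.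

Step 5
Reactants: 8 (4aS,5S,8aS)-4a,5-dimethyl-4a,5,6,8a-tetrahydronaphthalen-2(1H)-one
Product: 9 (4a'S,5'S,8a'S)-4a',5'-dimethyl-4a',5',6',8a'-tetrahydro-1'H-spiro[1,3-dioxolane-2,2'-naphthalene]
Conditions: (Me3SiOCH2)2, Me3SiOTf (5 mol%), CH2Cl2, −78 °C; pyridine
Reagents that add atoms: 1,2-bis(trimethylsilyloxy)ethane, C[Si](C)(C)OCCO[Si](C)(C)C
Why: Silyl-triflate-catalysed ketalisation with the bis-silyl ether of ethylene glycol masks C8 under aprotic conditions, the C6=C7 bond cannot migrate because C5 is quaternary, and the ketal lets ring B survive the oxidation and the metal–ammonia reduction of ring A.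

Step 6
Reactants: 9 (4a'S,5'S,8a'S)-4a',5'-dimethyl-4a',5',6',8a'-tetrahydro-1'H-spiro[1,3-dioxolane-2,2'-naphthalene]
Product: 11 (4a'S,5'R,8a'S)-4a',5'-dimethyl-4a',8a'-dihydro-1'H-spiro[1,3-dioxolane-2,2'-naphthalen]-6'(5'H)-one, via allylic tert-butyl peroxide 10 (not isolated)
Conditions: Rh2(caprolactamate)4 (1 mol%), t-BuOOH (5 equiv), K2CO3, CH2Cl2, rt
Reagents that add atoms: tert-butyl hydroperoxide, CC(C)(C)OO
Why: Radical allylic oxidation (hydrogen abstraction by tert-butylperoxyl, capture as the mixed peroxide, collapse to the enone) should go to C3, the only allylic methylene of C1=C2, since C6=C7 has no allylic hydrogen and the tertiary C10–H is flanked by the quaternary C5 and expected to lie near the nodal plane of the alkene in the favoured conformer.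

Step 7
Reactants: 11 (4a'S,5'R,8a'S)-4a',5'-dimethyl-4a',8a'-dihydro-1'H-spiro[1,3-dioxolane-2,2'-naphthalen]-6'(5'H)-one
Product: 13 (4aR,5R,6R,8aR)-6-hydroxy-4a,5-dimethyl-4a,5,6,7,8,8a-hexahydronaphthalen-2(1H)-one, via hydroxy ketal 12 (not isolated)
Conditions: Li, NH3(l), THF, t-BuOH, −78 °C; then EtOH, −33 °C; NH4Cl; then 1 M HCl, THF, rt
Reagents that add atoms: water, O
Why: Dissolving-metal reduction takes the enone through the C2=C3 enolate (so C4 is not enolised) to the ketone and on to the alcohol under thermodynamic control, which should give the equatorial C3–OH trans to the C4 methyl (3R) because the bicyclic ketal favours the ring-A chair with axial C5 methyl and equatorial C4 methyl, as in the reduction of 11-oxo steroids to equatorial alcohols; the isolated C6=C7 bond and the ketal are expected to survive, and the acid work-up unmasks the enone.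

Step 8
Reactants: 13 (4aR,5R,6R,8aR)-6-hydroxy-4a,5-dimethyl-4a,5,6,7,8,8a-hexahydronaphthalen-2(1H)-one
Product: 16 9-hydroxy derivative of 13 (1,6-dihydroxy-4a,5-dimethyl-4a,5,6,7,8,8a-hexahydronaphthalen-2(1H)-one, C9 epimers), via bis-silyl dienol ether 14 (not isolated), via bis-silyloxy enone 15 (not isolated)
Conditions: LiN(i-Pr)2 (2.3 equiv), THF, −78 °C; Me3SiCl; then mCPBA, NaHCO3, CH2Cl2, −20 → 0 °C; then 1 M HCl, THF, 0 °C
Reagents that add atoms: mCPBA, O=C(OO)c1cccc(Cl)c1
Why: Rubottom oxidation, in which the enone can be deprotonated only at C9 (the γ-carbon C5 is quaternary), the 2-silyloxy diene is epoxidised at its electron-rich C8=C9 bond and silyl migration gives the α'-silyloxy enone that is hydrolysed on work-up; the C9 configuration is of no consequence.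

Step 9
Reactants: 16 9-hydroxy derivative of 13
Product: 18 (4aR,5R,6R)-1,6-dihydroxy-4a,5-dimethyl-5,6,7,8-tetrahydronaphthalen-2(4aH)-one, via ene-dione 17 (not isolated)
Conditions: Cu(OAc)2 (2.2 equiv), MeOH, rt, N2
Reagents that add atoms: none
Why: Cu(OAc)2 oxidises α-ketols to 1,2-diones through the copper enediolate and leaves the isolated C3 alcohol alone, and the 8,9-dione can enolise only towards C10, which gives the diosphenol and removes the C10 stereocentre.

Step 10
Reactants: 18 (4aR,5R,6R)-1,6-dihydroxy-4a,5-dimethyl-5,6,7,8-tetrahydronaphthalen-2(4aH)-one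
Product: 20 (4aR,5R,6R)-1-[(tert-butyldimethylsilyl)oxy]-4a,5-dimethyl-6-[(triethylsilyl)oxy]-5,6,7,8-tetrahydronaphthalen-2(4aH)-one, via mono-silyl ether 19 (not isolated)
Conditions: t-BuMe2SiCl (1.1 equiv), Et3N, CH2Cl2, 0 °C; then Et3SiOTf, 2,6-lutidine, −78 → 0 °C
Reagents that add atoms: tert-butyldimethylsilyl chloride, CC(C)(C)[Si](C)(C)Cl; triethylsilyl triflate, CC[Si](CC)(CC)OS(=O)(=O)C(F)(F)F
Why: The acidic enol OH is silylated by the chloride/amine pair, under which the hindered secondary alcohol reacts slowly, and the C3–OH is then capped with the more reactive triflate, giving two silyl ethers of different lability (alkyl triethylsilyl ether acid-labile, enol silyl ether fluoride-labile).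

Step 11
Reactants: 20 (4aR,5R,6R)-1-[(tert-butyldimethylsilyl)oxy]-4a,5-dimethyl-6-[(triethylsilyl)oxy]-5,6,7,8-tetrahydronaphthalen-2(4aH)-one
Product: 22 (4aR,5R,6R)-1-[(tert-butyldimethylsilyl)oxy]-3-(2-hydroxypropan-2-yl)-4a,5-dimethyl-6-[(triethylsilyl)oxy]-4,4a,5,6,7,8-hexahydronaphthalen-2(3H)-one (C7 epimers), via lithium enolate 21 (not isolated)
Conditions: LiB(s-Bu)3H (1.1 equiv), THF, −78 °C; then acetone (5 equiv), −78 °C; AcOH
Reagents that add atoms: acetone, CC(C)=O
Why: Conjugate hydride addition to the β-unsubstituted C6 of the cross-conjugated dienone (the other β-carbon, C10, is fully substituted and part of the enol ether) gives the C7 enolate regiospecifically, and its aldol addition to acetone installs C11–C13; 1,4-reduction with enolate trapping is known for enones next to a quaternary carbon.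

Step 12
Reactants: 22 aldol adduct (C7 epimers)
Product: 24 (4aR,5R,6R)-1-[(tert-butyldimethylsilyl)oxy]-4a,5-dimethyl-3-(propan-2-ylidene)-6-[(triethylsilyl)oxy]-4,4a,5,6,7,8-hexahydronaphthalen-2(3H)-one, via mesylate 23 (not isolated)
Conditions: MeSO2Cl, Et3N, CH2Cl2, 0 °C; then DBU, rt
Reagents that add atoms: none
Why: Sulfonylation of the tertiary aldol hydroxyl and E1cB elimination through the C7 enolate give the conjugated tetrasubstituted C7=C11 bond, and the C7 centre disappears.

Step 13
Reactants: 24 (4aR,5R,6R)-1-[(tert-butyldimethylsilyl)oxy]-4a,5-dimethyl-3-(propan-2-ylidene)-6-[(triethylsilyl)oxy]-4,4a,5,6,7,8-hexahydronaphthalen-2(3H)-one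
Product: 25 (4aR,5R,6R)-1-[(tert-butyldimethylsilyl)oxy]-6-hydroxy-4a,5-dimethyl-3-(propan-2-ylidene)-4,4a,5,6,7,8-hexahydronaphthalen-2(3H)-one
Conditions: PPTS, MeOH, 0 °C → rt
Reagents that add atoms: none
Why: Acid-catalysed methanolysis removes the secondary triethylsilyl ether, while the tert-butyldimethylsilyl enol ether, whose oxygen is conjugated and poorly basic, is expected to persist as aryl silyl ethers do.

Step 14
Reactants: 26 ethyl 2-[bis(2,2,2-trifluoroethoxy)phosphoryl]propanoate
Product: 27 2-[bis(2,2,2-trifluoroethoxy)phosphoryl]propanoic acid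
Conditions: 4 M HCl, 1,4-dioxane, 80 °C
Reagents that add atoms: water, O
Why: Acid-catalysed hydrolysis cleaves the carboxylic ester, whereas the trifluoroethyl phosphonate esters resist acid (no substitution at CH2CF3) and would be attacked at phosphorus by hydroxide.

Step 15
Reactants: 25 (4aR,5R,6R)-1-[(tert-butyldimethylsilyl)oxy]-6-hydroxy-4a,5-dimethyl-3-(propan-2-ylidene)-4,4a,5,6,7,8-hexahydronaphthalen-2(3H)-one; 27 2-[bis(2,2,2-trifluoroethoxy)phosphoryl]propanoic acid
Product: 28 C3 ester of 25 with 27 (phosphonate α-carbon as a mixture of epimers)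
Conditions: DCC, DMAP (10 mol%), CH2Cl2, 0 °C → rt
Reagents that add atoms: none
Why: Steglich esterification of the equatorial C3–OH touches no stereocentre, and the phosphonate α-carbon becomes sp2 in step 18.

Step 16
Reactants: 29 angelic acid, (2Z)-2-methylbut-2-enoic acid; 30 2-bromoethanol
Product: 31 2-hydroxyethyl (2Z)-2-methylbut-2-enoate
Conditions: K2CO3, DMF, 40 °C
Reagents that add atoms: none
Why: O-alkylation of the carboxylate (SN2) forms the ester without activating the acyl group, so the (Z)-geometry of the angelate is not at risk.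

Step 17
Reactants: 31 2-hydroxyethyl (2Z)-2-methylbut-2-enoate
Product: 32 2-oxoethyl (2Z)-2-methylbut-2-enoate
Conditions: Dess–Martin periodinane, NaHCO3, CH2Cl2, 0 °C → rt
Reagents that add atoms: none
Why: Dess–Martin oxidation of the primary alcohol under buffered, non-basic conditions gives the α-acyloxy aldehyde, which is used at once.

Step 18
Reactants: 28 C3 phosphonopropanoate; 32 2-oxoethyl (2Z)-2-methylbut-2-enoate
Product: 33 9-O-(tert-butyldimethylsilyl) ether of the target
Conditions: KN(SiMe3)2 (1.0 equiv), 18-crown-6, THF, −78 °C; then 32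
Reagents that add atoms: none
Why: Still–Gennari olefination, in which the electron-poor oxaphosphetane from the bis(trifluoroethyl) phosphonate collapses faster than it equilibrates, should give the (Z)-trisubstituted enoate with CH2O cis to the ester carbonyl; forming the alkene on the ester avoids acyl activation of a (Z)-2-methyl enoic acid.

Step 19
Reactants: 33 9-O-(tert-butyldimethylsilyl) ether of the target
Product: 34 CNP0301409.1, (3R,4R,5R)-9-hydroxy-8-oxoeremophila-7(11),9-dien-3-yl (2Z)-2-methyl-4-{[(2Z)-2-methylbut-2-enoyl]oxy}but-2-enoate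
Conditions: HF·pyridine, pyridine, THF, 0 °C
Reagents that add atoms: none
Why: Buffered fluoride cleaves the enol silyl ether (the diosphenolate is a good leaving group on silicon) and should leave both unsaturated esters and the (Z)-alkenes alone.

**Compound list**

1 | ethyl 2-(2-methyl-1,3-dioxolan-2-yl)acetate (fructone) | CCOC(=O)CC1(C)OCCO1 | starting material
2 | 2-(2-methyl-1,3-dioxolan-2-yl)acetaldehyde | O=CCC1(C)OCCO1 | intermediate
3 | diethyl allylphosphonate | C=CCP(=O)(OCC)OCC | starting material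
4 | 2-methyl-2-[(2E)-penta-2,4-dien-1-yl]-1,3-dioxolane | C=C/C=C/CC1(C)OCCO1 | intermediate
5 | tiglaldehyde, (2E)-2-methylbut-2-enal | C/C=C(\C)C=O | starting material
6 | (1R,2S,6S)-1,6-dimethyl-2-[(2-methyl-1,3-dioxolan-2-yl)methyl]cyclohex-3-ene-1-carbaldehyde | O=C[C@]1(C)[C@@H](C)CC=C[C@@H]1CC2(C)OCCO2 | intermediate
7 | keto aldehyde (not isolated), (1R,2S,6S)-1,6-dimethyl-2-(2-oxopropyl)cyclohex-3-ene-1-carbaldehyde | O=C[C@]1(C)[C@@H](C)CC=C[C@@H]1CC(C)=O | intermediate
8 | (4aS,5S,8aS)-4a,5-dimethyl-4a,5,6,8a-tetrahydronaphthalen-2(1H)-one (cis-fused; C1=C2 and C6=C7–C8=O in eremophilane numbering) | C1C=C[C@@H]2CC(=O)C=C[C@]2(C)[C@H]1C | intermediate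
9 | (4a'S,5'S,8a'S)-4a',5'-dimethyl-4a',5',6',8a'-tetrahydro-1'H-spiro[1,3-dioxolane-2,2'-naphthalene] | C1C=C[C@@H]2CC3(OCCO3)C=C[C@]2(C)[C@H]1C | intermediate
10 | allylic tert-butyl peroxide (not isolated), 6'-(tert-butylperoxy) derivative of 9 (C3 of the eremophilane numbering, both epimers) | CC(C)(C)OOC1C=C[C@@H]2CC3(OCCO3)C=C[C@]2(C)[C@H]1C | intermediate
11 | (4a'S,5'R,8a'S)-4a',5'-dimethyl-4a',8a'-dihydro-1'H-spiro[1,3-dioxolane-2,2'-naphthalen]-6'(5'H)-one | O=C1C=C[C@@H]2CC3(OCCO3)C=C[C@]2(C)[C@H]1C | intermediate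
12 | hydroxy ketal (not isolated), (4a'R,5'R,6'R,8a'R)-4a',5'-dimethyl-4a',5',6',7',8',8a'-hexahydro-1'H-spiro[1,3-dioxolane-2,2'-naphthalen]-6'-ol | O[C@@H]1CC[C@@H]2CC3(OCCO3)C=C[C@]2(C)[C@H]1C | intermediate
13 | (4aR,5R,6R,8aR)-6-hydroxy-4a,5-dimethyl-4a,5,6,7,8,8a-hexahydronaphthalen-2(1H)-one | O[C@@H]1CC[C@@H]2CC(=O)C=C[C@]2(C)[C@H]1C | intermediate
14 | bis-silyl dienol ether (not isolated), 3-O-trimethylsilyl ether of the 8-(trimethylsilyloxy)-6,8-diene from 13 | C[Si](C)(C)O[C@@H]1CC[C@@H]2C=C(O[Si](C)(C)C)C=C[C@]2(C)[C@H]1C | intermediate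
15 | bis-silyloxy enone (not isolated), 3,9-bis(trimethylsilyloxy) derivative of 13 (C9 epimers) | C[Si](C)(C)O[C@@H]1CC[C@@H]2C(O[Si](C)(C)C)C(=O)C=C[C@]2(C)[C@H]1C | intermediate
16 | 9-hydroxy derivative of 13, 1,6-dihydroxy-4a,5-dimethyl-4a,5,6,7,8,8a-hexahydronaphthalen-2(1H)-one (C9 epimers) | O[C@@H]1CC[C@@H]2C(O)C(=O)C=C[C@]2(C)[C@H]1C | intermediate
17 | ene-dione (not isolated), 8,9-dioxo tautomer of 18 | O[C@@H]1CC[C@@H]2C(=O)C(=O)C=C[C@]2(C)[C@H]1C | intermediate
18 | (4aR,5R,6R)-1,6-dihydroxy-4a,5-dimethyl-5,6,7,8-tetrahydronaphthalen-2(4aH)-one | O[C@@H]1CCC2=C(O)C(=O)C=C[C@]2(C)[C@H]1C | intermediate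
19 | mono-silyl ether (not isolated), 1-O-(tert-butyldimethylsilyl) ether of 18 | O[C@@H]1CCC2=C(O[Si](C)(C)C(C)(C)C)C(=O)C=C[C@]2(C)[C@H]1C | intermediate
20 | (4aR,5R,6R)-1-[(tert-butyldimethylsilyl)oxy]-4a,5-dimethyl-6-[(triethylsilyl)oxy]-5,6,7,8-tetrahydronaphthalen-2(4aH)-one | CC[Si](CC)(CC)O[C@@H]1CCC2=C(O[Si](C)(C)C(C)(C)C)C(=O)C=C[C@]2(C)[C@H]1C | intermediate
21 | lithium enolate (not isolated), C7=C8 lithium enolate from 20 | CC[Si](CC)(CC)O[C@@H]1CCC2=C(O[Si](C)(C)C(C)(C)C)C(O[Li])=CC[C@]2(C)[C@H]1C | intermediate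
22 | (4aR,5R,6R)-1-[(tert-butyldimethylsilyl)oxy]-3-(2-hydroxypropan-2-yl)-4a,5-dimethyl-6-[(triethylsilyl)oxy]-4,4a,5,6,7,8-hexahydronaphthalen-2(3H)-one (C7 epimers) | CC[Si](CC)(CC)O[C@@H]1CCC2=C(O[Si](C)(C)C(C)(C)C)C(=O)C(C(C)(C)O)C[C@]2(C)[C@H]1C | intermediate
23 | mesylate (not isolated), tertiary methanesulfonate of 22 | CC[Si](CC)(CC)O[C@@H]1CCC2=C(O[Si](C)(C)C(C)(C)C)C(=O)C(C(C)(C)OS(C)(=O)=O)C[C@]2(C)[C@H]1C | intermediate
24 | (4aR,5R,6R)-1-[(tert-butyldimethylsilyl)oxy]-4a,5-dimethyl-3-(propan-2-ylidene)-6-[(triethylsilyl)oxy]-4,4a,5,6,7,8-hexahydronaphthalen-2(3H)-one | CC[Si](CC)(CC)O[C@@H]1CCC2=C(O[Si](C)(C)C(C)(C)C)C(=O)C(=C(C)C)C[C@]2(C)[C@H]1C | intermediate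
25 | (4aR,5R,6R)-1-[(tert-butyldimethylsilyl)oxy]-6-hydroxy-4a,5-dimethyl-3-(propan-2-ylidene)-4,4a,5,6,7,8-hexahydronaphthalen-2(3H)-one | O[C@@H]1CCC2=C(O[Si](C)(C)C(C)(C)C)C(=O)C(=C(C)C)C[C@]2(C)[C@H]1C | intermediate
26 | ethyl 2-[bis(2,2,2-trifluoroethoxy)phosphoryl]propanoate | CCOC(=O)C(C)P(=O)(OCC(F)(F)F)OCC(F)(F)F | starting material
27 | 2-[bis(2,2,2-trifluoroethoxy)phosphoryl]propanoic acid | CC(C(=O)O)P(=O)(OCC(F)(F)F)OCC(F)(F)F | intermediate
28 | C3 2-[bis(2,2,2-trifluoroethoxy)phosphoryl]propanoate of 25 (α-carbon epimers) | CC(C(=O)O[C@@H]1CCC2=C(O[Si](C)(C)C(C)(C)C)C(=O)C(=C(C)C)C[C@]2(C)[C@H]1C)P(=O)(OCC(F)(F)F)OCC(F)(F)F | intermediate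
29 | angelic acid, (2Z)-2-methylbut-2-enoic acid | C/C=C(/C)C(=O)O | starting material
30 | 2-bromoethanol | OCCBr | starting material
31 | 2-hydroxyethyl (2Z)-2-methylbut-2-enoate | C/C=C(/C)C(=O)OCCO | intermediate
32 | 2-oxoethyl (2Z)-2-methylbut-2-enoate | C/C=C(/C)C(=O)OCC=O | intermediate
33 | 9-O-(tert-butyldimethylsilyl) ether of the target | C/C=C(/C)C(=O)OC/C=C(/C)C(=O)O[C@@H]1CCC2=C(O[Si](C)(C)C(C)(C)C)C(=O)C(=C(C)C)C[C@]2(C)[C@H]1C | intermediate
34 | CNP0301409.1, (3R,4R,5R)-9-hydroxy-8-oxoeremophila-7(11),9-dien-3-yl (2Z)-2-methyl-4-{[(2Z)-2-methylbut-2-enoyl]oxy}but-2-enoate | C/C=C(/C)C(=O)OC/C=C(/C)C(=O)O[C@@H]1CCC2=C(O)C(=O)C(=C(C)C)C[C@]2(C)[C@H]1C | target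

**Step count**

Total: 19 steps. Longest linear sequence: 16 steps (steps 1–13, 15, 18, 19).

**Steps most likely to fail**

Step 3. The cycloaddition of a β-substituted enal with a 1-alkyl diene may be slow, facial selectivity may erode at the temperature needed, or the acid may open the ketal. The fallback sets out from 4 and 5. Me2AlCl (1 equiv) in CH2Cl2 at −78 → −20 °C should give the racemic endo adduct F1. Condensation with (1R,2R)-N,N'-dimethyl-1,2-diphenylethane-1,2-diamine (4 Å sieves, Et2O, rt) gives two diastereomeric imidazolidines. Chromatography should deliver the imidazolidine of the (1R,2S,6S) aldehyde F2, and two-phase hydrolysis (0.5 M HCl/Et2O, 0 °C) comes back to the route at 6.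

Step 6. Hydrogen abstraction may occur at the tertiary C10–H, or the allyl radical may take up oxygen at C1 and give the transposed enone. The fallback sets out from 9. SeO2 (0.5 equiv) with t-BuOOH in CH2Cl2 at rt hydroxylates by an ene reaction and [2,3] shift, which returns the alkene to C1=C2 and can place oxygen only at C3, giving the allylic alcohol F3 as a mixture of C3 epimers. Oxidation with MnO2 in CH2Cl2 comes back to the route at 11.

Step 11. Hydride may add 1,2 at C8 instead of 1,4 at the neopentyl C6, or the acetone aldolate may revert before the quench. The fallback sets out from 20. Homogeneous hydrogenation with H2 (1 atm) and (Ph3P)3RhCl in benzene saturates only the disubstituted C6=C7 bond and gives the saturated ketone F4. Kinetic deprotonation at C7 with LiN(i-Pr)2 (THF, −78 °C), transmetalation with ZnCl2 and addition of acetone comes back to the route at 22.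

**Further compounds**

F1 | step 3 | racemic (1R*,2S*,6S*)-1,6-dimethyl-2-[(2-methyl-1,3-dioxolan-2-yl)methyl]cyclohex-3-ene-1-carbaldehyde (racemate; one enantiomer drawn) | O=C[C@]1(C)[C@@H](C)CC=C[C@@H]1CC2(C)OCCO2
F2 | step 3 | (4R,5R)-1,3-dimethyl-4,5-diphenylimidazolidine carrying at C2 the (1R,2S,6S)-1,6-dimethyl-2-[(2-methyl-1,3-dioxolan-2-yl)methyl]cyclohex-3-en-1-yl group | CN1[C@H](c2ccccc2)[C@@H](c2ccccc2)N(C)C1[C@]3(C)[C@@H](C)CC=C[C@@H]3CC4(C)OCCO4
F3 | step 6 | 6'-hydroxy derivative of 9 (allylic alcohol at C3 of the eremophilane numbering, both epimers) | OC1C=C[C@@H]2CC3(OCCO3)C=C[C@]2(C)[C@H]1C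
F4 | step 11 | (4aR,5R,6R)-1-[(tert-butyldimethylsilyl)oxy]-4a,5-dimethyl-6-[(triethylsilyl)oxy]-4,4a,5,6,7,8-hexahydronaphthalen-2(3H)-one | CC[Si](CC)(CC)O[C@@H]1CCC2=C(O[Si](C)(C)C(C)(C)C)C(=O)CC[C@]2(C)[C@H]1C
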